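**Plan**
- Retrosynthesis: after end-game edits (phenol silyl ether off, CH2OH from CHO, C3 epimer), the oxolane C2–C3 bond is cut. The 2-aryl-oxolane-3-carbaldehyde is seen as the [1,3] O-to-C ring-contraction product of a seven-membered cyclic vinyl acetal, a 2-aryl-5-arylmethyl-4,5-dihydro-1,3-dioxepine.
- That ring is cut at the C5–CH2Ar bond (Mizoroki–Heck benzylation) and at the two acetal C–O bonds, giving 3,4,5-trimethoxybenzaldehyde, (Z)-but-2-ene-1,4-diol and a 3-silyloxy-4,5-dimethoxybenzyl ester.
- Forward: the 1,3-dioxepine acetal ring is made first; the benzyl group is joined with migration of the alkene into the enol ether position; a Lewis acid then contracts the seven-membered ring to the oxolane, O1 and C7 leaving the ring as the formyl group; epimerisation, reduction and desilylation finish.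
- Enabling feature: in the dioxepine the benzylic acetal carbon C2 (between O1 and O3, cation-stabilised by the trimethoxyphenyl ring) and the enol ether O1–C7=C6 share O1. Ionisation of C2–O1 sets free an oxocarbenium ion and an enol nucleophile held together through C6–C5–C4–O3–C2.
- Stereochemistry: one stereocenter (dioxepine C5 = oxolane C4) is set by a chiral palladium catalyst. C2 and C3 are relayed from it in the ring contraction (2,4-trans, 3,4-trans), and C3 is then moved to the 2,3-trans configuration through the enolisable aldehyde.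

Key step: step 6

Assumption: the sense of induction in step 5 cannot be predicted with certainty, so the ligand antipode that delivers the 5S product is used; the three starting materials 1, 5 and 6 are taken as commercial.

**Step 1**
Reactants: 1 3-hydroxy-4,5-dimethoxybenzaldehyde
Product: 2 3,4-dimethoxy-5-(triisopropylsilyloxy)benzaldehyde
Conditions: TIPSCl, imidazole, DMF, rt
Reagents that add atoms: triisopropylsilyl chloride, CC(C)[Si](Cl)(C(C)C)C(C)C
Why: Imidazole-promoted silyl ether formation masks the phenol for the palladium, Lewis acid and base steps, and the bulky aryl TIPS ether should survive all of them.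

**Step 2**
Reactants: 2 3,4-dimethoxy-5-(triisopropylsilyloxy)benzaldehyde
Product: 3 [3,4-dimethoxy-5-(triisopropylsilyloxy)phenyl]methanol
Conditions: NaBH4, MeOH, 0 °C
Reagents that add atoms: none
Why: Borohydride reduction of an aryl aldehyde to the benzylic alcohol; no stereocenter is involved.

**Step 3**
Reactants: 3 [3,4-dimethoxy-5-(triisopropylsilyloxy)phenyl]methanol
Product: 4 [3,4-dimethoxy-5-(triisopropylsilyloxy)phenyl]methyl trifluoroacetate
Conditions: (CF3CO)2O, pyridine, CH2Cl2, 0 °C; used directly
Reagents that add atoms: trifluoroacetic anhydride, O=C(OC(=O)C(F)(F)F)C(F)(F)F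
Why: O-Acylation gives a benzylic ester with a weakly coordinating leaving group, suited to oxidative addition; the electron-rich ester should be used without storage.

**Step 4**
Reactants: 5 3,4,5-trimethoxybenzaldehyde; 6 (Z)-but-2-ene-1,4-diol
Product: 7 2-(3,4,5-trimethoxyphenyl)-4,7-dihydro-1,3-dioxepine
Conditions: p-TsOH (cat.), toluene, reflux, Dean–Stark
Reagents that add atoms: none
Why: Acid-catalysed acetalisation with azeotropic removal of water; the cis diol closes the seven-membered acetal, which is achiral.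

**Step 5**
Reactants: 7 2-(3,4,5-trimethoxyphenyl)-4,7-dihydro-1,3-dioxepine (2 equiv); 4 [3,4-dimethoxy-5-(triisopropylsilyloxy)phenyl]methyl trifluoroacetate
Product: 8 (5S)-5-{[3,4-dimethoxy-5-(triisopropylsilyloxy)phenyl]methyl}-2-(3,4,5-trimethoxyphenyl)-4,5-dihydro-1,3-dioxepine
Conditions: Pd(dba)2 (5 mol %), BINOL-derived N,N-bis(1-phenylethyl)phosphoramidite (12 mol %, antipode giving 5S), Li2CO3, 4 Å MS, 1,4-dioxane, 60 °C
Reagents that add atoms: none
Why: Proposed new method: oxidative addition of the benzylic trifluoroacetate to zerovalent palladium should give a cationic η3-benzyl divalent palladium species that inserts the cis olefin of 7 in a syn fashion under control of the chiral ligand (new stereocenter C5, catalyst-controlled); the only syn β-hydrogen then sits on C7, so hydride elimination must deliver the enol ether and cannot erase C5, and both C2 epimers of 8 are usable; the closest known reaction types are the asymmetric Mizoroki–Heck arylation of 4,7-dihydro-1,3-dioxepines with aryl triflates and the asymmetric benzylic Heck reaction of five-membered cyclic olefins with benzyl trifluoroacetates.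

**Step 6**
Reactants: 8 (5S)-5-{[3,4-dimethoxy-5-(triisopropylsilyloxy)phenyl]methyl}-2-(3,4,5-trimethoxyphenyl)-4,5-dihydro-1,3-dioxepine (both C2 epimers)
Product: 10 (2R,3S,4S)-4-{[3,4-dimethoxy-5-(triisopropylsilyloxy)phenyl]methyl}-2-(3,4,5-trimethoxyphenyl)oxolane-3-carbaldehyde, via oxocarbenium silyl enol ether triflate 9 (not isolated)
Conditions: TMSOTf (10 mol %), 4 Å MS, CH2Cl2, −78 °C, short time; Et3N quench at −78 °C
Reagents that add atoms: none
Why: TMSOTf silylates the enol ether oxygen O1 and the C2–O1 bond ionises to an E-oxocarbenium ion, stabilised by the trimethoxyphenyl ring, that carries a Z-silyl enol ether on the O3–C4–C5 tether (9); C6 then adds to C2 in an intramolecular Mukaiyama/Prins-type step and loss of the silyl group from the new carbonyl oxygen returns the catalyst, a net [1,3] O-to-C shift that shrinks the seven-membered ring to the oxolane by expelling O1 and C7 as the formyl group. The closest known reaction type is the Lewis-acid-mediated ring contraction of 2,5-disubstituted 4,5-dihydro-1,3-dioxepines to 2,3,4-trisubstituted oxolane-3-carbaldehydes. The oxolane closes by C–C bond formation in a 5-endo-trig mode at the oxocarbenium carbon, exo with respect to the enol double bond. C3 is controlled by C4: allylic 1,3-strain with the Z-silyloxy group keeps the C4–H bond in the enol plane, and the tether delivers C2 to the enol face opposite the arylmethyl group (3,4-trans). C2 is controlled by the E-oxocarbenium geometry with the aryl group pseudo-equatorial and by the compact synclinal approach that this rearrangement follows under kinetic conditions (2,3-cis, hence 2,4-trans); both C2 epimers of 8 converge because C2 becomes trigonal. The step needs kinetic control: low temperature, catalytic acid and a cold amine quench should prevent re-ionisation (which would drain to the all-trans isomer), and the near, highly nucleophilic enol silane should outrun Friedel–Crafts attack by the electron-rich arylmethyl ring.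

**Step 7**
Reactants: 10 (2R,3S,4S)-4-{[3,4-dimethoxy-5-(triisopropylsilyloxy)phenyl]methyl}-2-(3,4,5-trimethoxyphenyl)oxolane-3-carbaldehyde
Product: 11 (2R,3R,4S)-4-{[3,4-dimethoxy-5-(triisopropylsilyloxy)phenyl]methyl}-2-(3,4,5-trimethoxyphenyl)oxolane-3-carbaldehyde
Conditions: DBU (0.2 equiv), CH2Cl2, 0 °C to rt; chromatography, recovered 10 resubmitted
Reagents that add atoms: none
Why: Base-mediated epimerisation through the aldehyde enolate inverts only C3 and should favour 11, because the costly cis contact between the formyl group and the ring-bound aryl group is exchanged for a milder cis contact with the arylmethyl group.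

**Step 8**
Reactants: 11 (2R,3R,4S)-4-{[3,4-dimethoxy-5-(triisopropylsilyloxy)phenyl]methyl}-2-(3,4,5-trimethoxyphenyl)oxolane-3-carbaldehyde
Product: 12 [(2R,3S,4S)-4-{[3,4-dimethoxy-5-(triisopropylsilyloxy)phenyl]methyl}-2-(3,4,5-trimethoxyphenyl)oxolan-3-yl]methanol
Conditions: NaBH4, MeOH/THF, 0 °C
Reagents that add atoms: none
Why: Borohydride reduction of the aldehyde at low temperature fixes the C3 configuration before it can re-equilibrate.

**Step 9**
Reactants: 12 [(2R,3S,4S)-4-{[3,4-dimethoxy-5-(triisopropylsilyloxy)phenyl]methyl}-2-(3,4,5-trimethoxyphenyl)oxolan-3-yl]methanol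
Product: 13 5-{[(3S,4S,5R)-4-(hydroxymethyl)-5-(3,4,5-trimethoxyphenyl)oxolan-3-yl]methyl}-2,3-dimethoxyphenol (CNP0121704.1)
Conditions: TBAF, AcOH, THF, 0 °C to rt
Reagents that add atoms: none
Why: Buffered fluoride cleaves the aryl silyl ether without base- or acid-induced opening of the benzylic oxolane.

**Compound list**
1 | 3-hydroxy-4,5-dimethoxybenzaldehyde | O=Cc1cc(O)c(OC)c(OC)c1 | starting material
2 | 3,4-dimethoxy-5-(triisopropylsilyloxy)benzaldehyde | O=Cc1cc(O[Si](C(C)C)(C(C)C)C(C)C)c(OC)c(OC)c1 | intermediate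
3 | [3,4-dimethoxy-5-(triisopropylsilyloxy)phenyl]methanol | OCc1cc(O[Si](C(C)C)(C(C)C)C(C)C)c(OC)c(OC)c1 | intermediate
4 | [3,4-dimethoxy-5-(triisopropylsilyloxy)phenyl]methyl trifluoroacetate | FC(F)(F)C(=O)OCc1cc(O[Si](C(C)C)(C(C)C)C(C)C)c(OC)c(OC)c1 | intermediate
5 | 3,4,5-trimethoxybenzaldehyde | COc1cc(C=O)cc(OC)c1OC | starting material
6 | (Z)-but-2-ene-1,4-diol | OC/C=C\CO | starting material
7 | 2-(3,4,5-trimethoxyphenyl)-4,7-dihydro-1,3-dioxepine | COc1cc(cc(OC)c1OC)C1OCC=CCO1 | intermediate
8 | (5S)-5-{[3,4-dimethoxy-5-(triisopropylsilyloxy)phenyl]methyl}-2-(3,4,5-trimethoxyphenyl)-4,5-dihydro-1,3-dioxepine, mixture of C2 epimers | COc1cc(cc(OC)c1OC)C1OC[C@@H](Cc2cc(O[Si](C(C)C)(C(C)C)C(C)C)c(OC)c(OC)c2)C=CO1 | intermediate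
9 | oxocarbenium silyl enol ether triflate: E-configured O-alkyl oxocarbenium ion of 3,4,5-trimethoxybenzaldehyde tethered to the (S)-configured Z-trimethylsilyl enol ether | COc1cc(cc(OC)c1OC)/C=[O+]/C[C@@H](Cc1cc(O[Si](C(C)C)(C(C)C)C(C)C)c(OC)c(OC)c1)/C=C\O[Si](C)(C)C.[O-]S(=O)(=O)C(F)(F)F | intermediate (not isolated)
10 | (2R,3S,4S)-4-{[3,4-dimethoxy-5-(triisopropylsilyloxy)phenyl]methyl}-2-(3,4,5-trimethoxyphenyl)oxolane-3-carbaldehyde (2,3-cis, 3,4-trans) | COc1cc(C[C@@H]2CO[C@@H](c3cc(OC)c(OC)c(OC)c3)[C@H]2C=O)cc(O[Si](C(C)C)(C(C)C)C(C)C)c1OC | intermediate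
11 | (2R,3R,4S)-4-{[3,4-dimethoxy-5-(triisopropylsilyloxy)phenyl]methyl}-2-(3,4,5-trimethoxyphenyl)oxolane-3-carbaldehyde (2,3-trans, 3,4-cis) | COc1cc(C[C@@H]2CO[C@@H](c3cc(OC)c(OC)c(OC)c3)[C@@H]2C=O)cc(O[Si](C(C)C)(C(C)C)C(C)C)c1OC | intermediate
12 | [(2R,3S,4S)-4-{[3,4-dimethoxy-5-(triisopropylsilyloxy)phenyl]methyl}-2-(3,4,5-trimethoxyphenyl)oxolan-3-yl]methanol | COc1cc(C[C@@H]2CO[C@@H](c3cc(OC)c(OC)c(OC)c3)[C@@H]2CO)cc(O[Si](C(C)C)(C(C)C)C(C)C)c1OC | intermediate
13 | 5-{[(3S,4S,5R)-4-(hydroxymethyl)-5-(3,4,5-trimethoxyphenyl)oxolan-3-yl]methyl}-2,3-dimethoxyphenol | COc1cc(C[C@@H]2CO[C@@H](c3cc(OC)c(OC)c(OC)c3)[C@@H]2CO)cc(O)c1OC | target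

**Step count**
Total: 9 steps. Longest linear sequence: 8 steps (steps 1–3 and 5–9, from compound 1).

**Steps most likely to fail**

1. Step 5 (proposed new method). The η3-benzyl palladium species may insert too slowly into the unactivated olefin, so that reduction or homocoupling of the benzyl unit wins. The enantiotopic olefin carbons may be poorly distinguished, or the double bond may migrate out of the enol ether position. The fallback uses known chemistry, sets out from 3 and 5, and comes back at 8. Alcohol 3 would be converted with PPh3 and N-chlorosuccinimide into 5-(chloromethyl)-2,3-dimethoxyphenyl triisopropylsilyl ether F1. Palladium-catalysed syn hydrostannation of but-2-yne-1,4-diol (Bu3SnH, PdCl2(PPh3)2) would give (E)-2-(tributylstannyl)but-2-ene-1,4-diol F2. Stille coupling of F1 with F2 (Pd(PPh3)4, toluene, 90 °C) would give (Z)-2-{[3,4-dimethoxy-5-(triisopropylsilyloxy)phenyl]methyl}but-2-ene-1,4-diol F3. Acetalisation of F3 with 5, as in step 4, would give 5-{[3,4-dimethoxy-5-(triisopropylsilyloxy)phenyl]methyl}-2-(3,4,5-trimethoxyphenyl)-4,7-dihydro-1,3-dioxepine F4. Asymmetric double-bond isomerisation of this cyclic allyl acetal with a nickel hydride formed from NiBr2(Me-DuPHOS) and LiBHEt3 (ligand antipode chosen for 5S) should place nickel on the less substituted C6 and hydrogen on C5, and β-hydride elimination from C7 would then give 8.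

2. Step 6. Re-ionisation of the product may equilibrate C2 and C3 toward the all-trans isomer, the oxocarbenium ion may be captured by the electron-rich arylmethyl ring, or adventitious acid may hydrolyse the vinyl acetal. The fallback sets out from 8 and comes back at 12, bypassing steps 6–8. Mild aqueous acid (AcOH, THF, water) would hydrolyse 8 to (4S)-4-{[3,4-dimethoxy-5-(triisopropylsilyloxy)phenyl]methyl}oxolan-2-ol F5, with recovery of 5. Oxidation (TEMPO, PhI(OAc)2) would give (4S)-4-{[3,4-dimethoxy-5-(triisopropylsilyloxy)phenyl]methyl}oxolan-2-one F6. Its lithium enolate (LDA, THF, −78 °C) should add to 5 anti to the C4 substituent and give (3R,4S)-3-[hydroxy(3,4,5-trimethoxyphenyl)methyl]-4-{[3,4-dimethoxy-5-(triisopropylsilyloxy)phenyl]methyl}oxolan-2-one F7 as a carbinol mixture. LiBH4 reduction would give (2S,3S)-2-[hydroxy(3,4,5-trimethoxyphenyl)methyl]-3-{[3,4-dimethoxy-5-(triisopropylsilyloxy)phenyl]methyl}butane-1,4-diol F8. Acid-mediated cyclisation through the benzylic cation (camphorsulfonic acid, CH2Cl2) should close the oxolane with the aryl group trans to the hydroxymethyl group and give 12.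

3. Step 7. The thermodynamic preference for 11 may be too small, or the enolate may open the ring by β-alkoxide elimination. The fallback replaces thermodynamic by kinetic control, sets out from 10 and comes back at 11. Aldehyde 10 would be converted (TMSCl, Et3N, NaI, MeCN) into [(2S,4S)-4-{[3,4-dimethoxy-5-(triisopropylsilyloxy)phenyl]methyl}-2-(3,4,5-trimethoxyphenyl)oxolan-3-ylidene]methyl trimethylsilyl ether F9. Cold protodesilylation with dilute aqueous acid in THF then delivers the proton to C3 from the less hindered face. If equilibration fails because the arylmethyl group is the more demanding neighbour, this kinetic protonation should occur from the aryl-bearing face and give 11.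

**Further compounds**
F1 | step 5 | 5-(chloromethyl)-2,3-dimethoxyphenyl triisopropylsilyl ether | ClCc1cc(O[Si](C(C)C)(C(C)C)C(C)C)c(OC)c(OC)c1
F2 | step 5 | (E)-2-(tributylstannyl)but-2-ene-1,4-diol | OC/C=C(\CO)[Sn](CCCC)(CCCC)CCCC
F3 | step 5 | (Z)-2-{[3,4-dimethoxy-5-(triisopropylsilyloxy)phenyl]methyl}but-2-ene-1,4-diol | OC/C=C(\CO)Cc1cc(O[Si](C(C)C)(C(C)C)C(C)C)c(OC)c(OC)c1
F4 | step 5 | 5-{[3,4-dimethoxy-5-(triisopropylsilyloxy)phenyl]methyl}-2-(3,4,5-trimethoxyphenyl)-4,7-dihydro-1,3-dioxepine | COc1cc(cc(OC)c1OC)C1OCC=C(Cc2cc(O[Si](C(C)C)(C(C)C)C(C)C)c(OC)c(OC)c2)CO1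
F5 | step 6 | (4S)-4-{[3,4-dimethoxy-5-(triisopropylsilyloxy)phenyl]methyl}oxolan-2-ol | OC1C[C@H](Cc2cc(O[Si](C(C)C)(C(C)C)C(C)C)c(OC)c(OC)c2)CO1
F6 | step 6 | (4S)-4-{[3,4-dimethoxy-5-(triisopropylsilyloxy)phenyl]methyl}oxolan-2-one | O=C1C[C@H](Cc2cc(O[Si](C(C)C)(C(C)C)C(C)C)c(OC)c(OC)c2)CO1
F7 | step 6 | (3R,4S)-3-[hydroxy(3,4,5-trimethoxyphenyl)methyl]-4-{[3,4-dimethoxy-5-(triisopropylsilyloxy)phenyl]methyl}oxolan-2-one | O=C1[C@@H](C(O)c2cc(OC)c(OC)c(OC)c2)[C@H](Cc2cc(O[Si](C(C)C)(C(C)C)C(C)C)c(OC)c(OC)c2)CO1
F8 | step 6 | (2S,3S)-2-[hydroxy(3,4,5-trimethoxyphenyl)methyl]-3-{[3,4-dimethoxy-5-(triisopropylsilyloxy)phenyl]methyl}butane-1,4-diol | OC[C@@H](C(O)c1cc(OC)c(OC)c(OC)c1)[C@H](Cc1cc(O[Si](C(C)C)(C(C)C)C(C)C)c(OC)c(OC)c1)CO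
F9 | step 7 | [(2S,4S)-4-{[3,4-dimethoxy-5-(triisopropylsilyloxy)phenyl]methyl}-2-(3,4,5-trimethoxyphenyl)oxolan-3-ylidene]methyl trimethylsilyl ether | COc1cc(C[C@@H]2CO[C@@H](c3cc(OC)c(OC)c(OC)c3)C2=CO[Si](C)(C)C)cc(O[Si](C(C)C)(C(C)C)C(C)C)c1OC
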